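**Strategy.** The five-membered ring (C1–C2(=O)–C3–C3a–C7a, indene numbering) is heptan-4-one in disguise, and C7a becomes α to a carbonyl if C7 is carried as a ketone. The C7a–C1 bond is then the 2,3-bond of a 1,4-diketone. Heptan-4-one is first attached through C3 to C3a of a chiral cyclohexadienone (Michael addition). The precursor of the key step is therefore a cyclohexenone bearing a 4-oxoheptan-3-yl chain. Intramolecular oxidative coupling of its bis-enolate forms C7a–C1 and closes the cyclopentanone; C7a, C1 and C3 are epimerizable and settle into the trans-fused, all-trans array. The C7 ketone later delivers the C5 quaternary centre and the C6=C7 ethyl alkene.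

Key step: step 7

Remark on the chemistry: atom numbers C1–C7a are the hexahydroindene numbers of the target; the tert-butoxycarbonyl group (not the ethyl group) on C4 is assumed to control the face of the addition at C3a.

Step 1
Reactants: 1 tert-butyl 3-oxopentanoate
Product: 2 tert-butyl 2-ethyl-3-oxopentanoate (racemic)
Conditions: EtI, K2CO3, acetone, reflux
Reagents that add atoms: iodoethane, CCI
Why: C-alkylation (SN2) of the stabilized β-keto ester enolate should occur cleanly at the central carbon under mild carbonate conditions, and the new centre is configurationally labile and is fixed only in step 2.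

Step 2
Reactants: 2 tert-butyl 2-ethyl-3-oxopentanoate; 3 but-3-en-2-one
Product: 4 tert-butyl (2R)-2-ethyl-5-oxo-2-propanoylhexanoate
Conditions: 9-O-(9-phenanthryl)cupreidine (10 mol%), CH2Cl2, −24 °C
Reagents that add atoms: none
Why: Catalytic asymmetric Michael addition under bifunctional cinchona-alkaloid catalysis, in which the quinuclidine nitrogen forms the enolate and the 6'-hydroxyl group binds the enone, should set the quaternary centre (C4 of the target) by catalyst control, the cupreine-derived pseudo-enantiomer being the remedy if the sense of induction has to be reversed.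

Step 3
Reactants: 4 tert-butyl (2R)-2-ethyl-5-oxo-2-propanoylhexanoate
Product: 6 tert-butyl (1R)-1,2-diethyl-4-oxocyclohex-2-ene-1-carboxylate, via ketol 5 (not isolated)
Conditions: pyrrolidine (0.3 equiv), AcOH (0.3 equiv), toluene, 80 °C
Reagents that add atoms: none
Why: Second stage of a Robinson annulation (enamine aldol condensation): pyrrolidine condenses with the unhindered methyl ketone, the enamine attacks the propanoyl carbonyl in a six-membered closure, and dehydration gives the conjugated enone without touching the quaternary centre.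

Step 4
Reactants: 6 tert-butyl (1R)-1,2-diethyl-4-oxocyclohex-2-ene-1-carboxylate
Product: 8 tert-butyl (1R)-1,2-diethyl-4-oxocyclohexa-2,5-diene-1-carboxylate, via silyl dienol ether 7 (not isolated)
Conditions: LiN(iPr)2, THF, −78 °C; Me3SiCl; then Pd(OAc)2 (1.05 equiv), MeCN, rt
Reagents that add atoms: none
Why: Kinetic α'-deprotonation gives the cross-conjugated dienolate, whose silyl ether should undergo Saegusa–Ito dehydrogenation (oxo-π-allylpalladium formation, β-hydride elimination) to place the new double bond regiospecifically between ring carbons 5 and 6.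

Step 5
Reactants: 9 heptan-4-one
Product: 10 (Z)-trimethyl(hept-3-en-4-yloxy)silane
Conditions: Me3SiOTf, Et3N, CH2Cl2, 0 °C
Reagents that add atoms: trimethylsilyl trifluoromethanesulfonate, C[Si](C)(C)OS(=O)(=O)C(F)(F)F
Why: Soft enolization and O-silylation of a symmetrical ketone (silyl enol ether formation) can give only one constitutional isomer, and the alkene geometry is irrelevant downstream.

Step 6
Reactants: 8 tert-butyl (1R)-1,2-diethyl-4-oxocyclohexa-2,5-diene-1-carboxylate; 10 (Z)-trimethyl(hept-3-en-4-yloxy)silane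
Product: 12 tert-butyl (1R,6R)-1,2-diethyl-4-oxo-6-(4-oxoheptan-3-yl)cyclohex-2-ene-1-carboxylate, via silyl dienol ether 11 (not isolated)
Conditions: HNTf2 (5 mol%), CH2Cl2, −78 °C; then 1 M HCl, THF, 0 °C
Reagents that add atoms: none
Why: In this Mukaiyama–Michael addition (silyl triflimide formed from HNTf2 as Lewis acid) the enol silane should attack the only unsubstituted β-carbon of the dienone on the face anti to the tert-butoxycarbonyl group of the adjacent quaternary carbon (the larger and more electron-withdrawing substituent), which sets C3a with the side chain cis to the C-ethyl group, while the side-chain centre forms as a mixture that is equilibrated in step 7.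

Step 7
Reactants: 12 tert-butyl (1R,6R)-1,2-diethyl-4-oxo-6-(4-oxoheptan-3-yl)cyclohex-2-ene-1-carboxylate
Product: 14 tert-butyl (1S,3S,3aS,4R,7aR)-1,3,4,5-tetraethyl-2,7-dioxo-2,3,3a,4,7,7a-hexahydro-1H-indene-4-carboxylate, via dilithium bis-enolate 13 (not isolated)
Conditions: LiN(iPr)2 (2.3 equiv), THF, −78 °C; Fe(acac)3 (2.2 equiv), −78 °C to rt, 0.01 M; then DBU (0.2 equiv), CH2Cl2, rt
Reagents that add atoms: none
Why: Double deprotonation gives the cross-conjugated dienolate of the enone (at the future C7a) and the kinetic enolate of the side-chain ketone at its CH2 (future C1); single-electron oxidation by trivalent iron generates an α-keto radical at C1 that adds to the dienolate carbon C7a, and a second oxidation delivers the 1,4-diketone. The closest known reaction type is the intramolecular oxidative coupling of ketone bis-enolates (oxidative enolate coupling). The cyclopentanone closes in a 5-exo-trig radical addition onto the exocyclic C7a=C7 enolate bond, a mode free of the enolendo penalty that blocks polar α-alkylation across this bond. The three centres touched (C7a, C1, C3) are all α to a carbonyl, so DBU should set them under thermodynamic control, with both ring bonds at C3a/C7a equatorial (trans fusion) and each ethyl trans to its ring neighbour; any minor cis-fused epimer is separated and re-equilibrated. The step needs regioselective enolization (α' rather than γ of the enone, CH2 rather than CH of the side chain), secured by kinetic deprotonation at −78 °C, and intra- over intermolecular coupling, secured by high dilution and the five-membered transition state. The non-epimerizable C3a is already fixed, so the equilibration only has to bring the new bond into the trans relationship with it.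

Step 8
Reactants: 14 tert-butyl (1S,3S,3aS,4R,7aR)-1,3,4,5-tetraethyl-2,7-dioxo-2,3,3a,4,7,7a-hexahydro-1H-indene-4-carboxylate; 15 (E)-(2-bromoethenyl)benzene
Product: 18 tert-butyl (1S,3S,3aR,4R,5S,7aR)-1,3,4,5-tetraethyl-2-oxo-5-[(E)-2-phenylethenyl]-7-[(trifluoromethanesulfonyl)oxy]-2,3,3a,4,5,7a-hexahydro-1H-indene-4-carboxylate, via lithium bis[(E)-2-phenylethenyl]cuprate 16 (not isolated), via silyl enol ether 17 (not isolated)
Conditions: 15 (3 equiv), t-BuLi (6 equiv), Et2O, −78 °C; CuI (1.5 equiv); then 14, Me3SiCl, THF, −78 to −30 °C; then CsF, PhNTf2, DME, rt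
Reagents that add atoms: N-phenylbis(trifluoromethanesulfonimide), O=S(=O)(N(c1ccccc1)S(=O)(=O)C(F)(F)F)C(F)(F)F
Why: In this Me3SiCl-accelerated conjugate addition of an alkenyl cuprate, followed by fluoride-triggered triflation of the regiodefined silyl enol ether, the ethyl group at C4 of the trans-fused bicycle is pseudoaxial, so the cuprate should enter the β-carbon axially on the opposite face (syn only to the axial hydrogen at C3a) and place the styryl group at C5 cis to the ester, the (E) geometry of 15 being retained through halogen–lithium exchange and transmetalation.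

Step 9
Reactants: 18 tert-butyl (1S,3S,3aR,4R,5S,7aR)-1,3,4,5-tetraethyl-2-oxo-5-[(E)-2-phenylethenyl]-7-[(trifluoromethanesulfonyl)oxy]-2,3,3a,4,5,7a-hexahydro-1H-indene-4-carboxylate
Product: 19 tert-butyl (1S,3S,3aR,4R,5S,7aR)-1,3,4,5,7-pentaethyl-2-oxo-5-[(E)-2-phenylethenyl]-2,3,3a,4,5,7a-hexahydro-1H-indene-4-carboxylate
Conditions: Et2Zn (1.5 equiv), Pd(dppf)Cl2 (5 mol%), THF, 50 °C
Reagents that add atoms: diethylzinc, CC[Zn]CC
Why: Negishi cross-coupling (oxidative addition of the enol triflate to zerovalent palladium, transmetalation from zinc, reductive elimination, with dppf suppressing β-hydride elimination of the ethyl group) should install the C7 ethyl group on the existing C6=C7 double bond without affecting any stereocentre.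

Step 10
Reactants: 19 tert-butyl (1S,3S,3aR,4R,5S,7aR)-1,3,4,5,7-pentaethyl-2-oxo-5-[(E)-2-phenylethenyl]-2,3,3a,4,5,7a-hexahydro-1H-indene-4-carboxylate
Product: 21 (1S,3S,3aR,4R,5S,7aR)-1,3,4,5,7-pentaethyl-2-oxo-5-[(E)-2-phenylethenyl]-2,3,3a,4,5,7a-hexahydro-1H-indene-4-carboxylic acid, via trimethylsilyl ester 20 (not isolated)
Conditions: Me3SiOTf, 2,6-lutidine, CH2Cl2, 0 °C to rt; then H2O
Reagents that add atoms: none
Why: Silyl-triflate-mediated cleavage of the tert-butyl ester (O-silylation, loss of 2-methylpropene, hydrolysis of the silyl ester) should free the hindered acid under non-protic conditions that leave the trisubstituted alkene, the styrene and the already equilibrated α-centres of the ketone untouched.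

**Compound list**

1 | tert-butyl 3-oxopentanoate | CCC(=O)CC(=O)OC(C)(C)C | starting material
2 | tert-butyl 2-ethyl-3-oxopentanoate (racemic) | CCC(=O)C(CC)C(=O)OC(C)(C)C | intermediate
3 | but-3-en-2-one | CC(=O)C=C | starting material
4 | tert-butyl (2R)-2-ethyl-5-oxo-2-propanoylhexanoate | CC[C@](C(=O)OC(C)(C)C)(C(=O)CC)CCC(C)=O | intermediate
5 | tert-butyl (1R)-1,2-diethyl-2-hydroxy-4-oxocyclohexane-1-carboxylate (ketol, epimers at C2, not isolated) | CC[C@]1(C(=O)OC(C)(C)C)C(O)(CC)CC(=O)CC1 | intermediate
6 | tert-butyl (1R)-1,2-diethyl-4-oxocyclohex-2-ene-1-carboxylate | CC[C@]1(C(=O)OC(C)(C)C)C(CC)=CC(=O)CC1 | intermediate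
7 | tert-butyl (1R)-1,2-diethyl-4-(trimethylsilyloxy)cyclohexa-2,4-diene-1-carboxylate (not isolated) | CC[C@]1(C(=O)OC(C)(C)C)C(CC)=CC(O[Si](C)(C)C)=CC1 | intermediate
8 | tert-butyl (1R)-1,2-diethyl-4-oxocyclohexa-2,5-diene-1-carboxylate | CC[C@]1(C(=O)OC(C)(C)C)C(CC)=CC(=O)C=C1 | intermediate
9 | heptan-4-one | CCCC(=O)CCC | starting material
10 | (Z)-trimethyl(hept-3-en-4-yloxy)silane | CC/C=C(/CCC)O[Si](C)(C)C | intermediate
11 | tert-butyl (1R,6R)-1,2-diethyl-6-(4-oxoheptan-3-yl)-4-(trimethylsilyloxy)cyclohexa-2,4-diene-1-carboxylate (side-chain epimers, not isolated) | CC[C@]1(C(=O)OC(C)(C)C)C(CC)=CC(O[Si](C)(C)C)=C[C@@H]1C(CC)C(=O)CCC | intermediate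
12 | tert-butyl (1R,6R)-1,2-diethyl-4-oxo-6-(4-oxoheptan-3-yl)cyclohex-2-ene-1-carboxylate (side-chain epimers) | CC[C@]1(C(=O)OC(C)(C)C)C(CC)=CC(=O)C[C@@H]1C(CC)C(=O)CCC | intermediate
13 | dilithium bis-enolate of 12 (not isolated) | [Li+].[Li+].CC[C@]1(C(=O)OC(C)(C)C)C(CC)=CC([O-])=C[C@@H]1C(CC)C([O-])=CCC | intermediate
14 | tert-butyl (1S,3S,3aS,4R,7aR)-1,3,4,5-tetraethyl-2,7-dioxo-2,3,3a,4,7,7a-hexahydro-1H-indene-4-carboxylate | CC[C@]1(C(=O)OC(C)(C)C)C(CC)=CC(=O)[C@@H]2[C@@H]1[C@H](CC)C(=O)[C@H]2CC | intermediate
15 | (E)-(2-bromoethenyl)benzene | Br/C=C/c1ccccc1 | starting material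
16 | lithium bis[(E)-2-phenylethenyl]cuprate (monovalent copper, not isolated) | [Li+].[Cu-](/C=C/c1ccccc1)/C=C/c1ccccc1 | intermediate
17 | tert-butyl (1S,3S,3aR,4R,5S,7aR)-1,3,4,5-tetraethyl-2-oxo-5-[(E)-2-phenylethenyl]-7-(trimethylsilyloxy)-2,3,3a,4,5,7a-hexahydro-1H-indene-4-carboxylate (not isolated) | C[Si](C)(C)OC1=C[C@@](/C=C/c2ccccc2)(CC)[C@](CC)(C(=O)OC(C)(C)C)[C@@H]2[C@@H]1[C@H](CC)C(=O)[C@H]2CC | intermediate
18 | tert-butyl (1S,3S,3aR,4R,5S,7aR)-1,3,4,5-tetraethyl-2-oxo-5-[(E)-2-phenylethenyl]-7-[(trifluoromethanesulfonyl)oxy]-2,3,3a,4,5,7a-hexahydro-1H-indene-4-carboxylate | O=S(=O)(OC1=C[C@@](/C=C/c2ccccc2)(CC)[C@](CC)(C(=O)OC(C)(C)C)[C@@H]2[C@@H]1[C@H](CC)C(=O)[C@H]2CC)C(F)(F)F | intermediate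
19 | tert-butyl (1S,3S,3aR,4R,5S,7aR)-1,3,4,5,7-pentaethyl-2-oxo-5-[(E)-2-phenylethenyl]-2,3,3a,4,5,7a-hexahydro-1H-indene-4-carboxylate | CCC1=C[C@@](/C=C/c2ccccc2)(CC)[C@](CC)(C(=O)OC(C)(C)C)[C@@H]2[C@@H]1[C@H](CC)C(=O)[C@H]2CC | intermediate
20 | trimethylsilyl (1S,3S,3aR,4R,5S,7aR)-1,3,4,5,7-pentaethyl-2-oxo-5-[(E)-2-phenylethenyl]-2,3,3a,4,5,7a-hexahydro-1H-indene-4-carboxylate (not isolated) | CCC1=C[C@@](/C=C/c2ccccc2)(CC)[C@](CC)(C(=O)O[Si](C)(C)C)[C@@H]2[C@@H]1[C@H](CC)C(=O)[C@H]2CC | intermediate
21 | (1S,3S,3aR,4R,5S,7aR)-1,3,4,5,7-pentaethyl-2-oxo-5-[(E)-2-phenylethenyl]-2,3,3a,4,5,7a-hexahydro-1H-indene-4-carboxylic acid | CCC1=C[C@@](/C=C/c2ccccc2)(CC)[C@](CC)(C(=O)O)[C@@H]2[C@@H]1[C@H](CC)C(=O)[C@H]2CC | target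

**Step count.** Total: 10 steps. Longest linear sequence: 9 steps (steps 1–4 and 6–10; step 5 is a one-step side branch).

**Steps most likely to fail, with fallbacks**

1. Step 7. The bis-enolate may form incompletely, and intermolecular or over-oxidative coupling may compete with ring closure. The fallback sets out from 12 and comes back at 14. The two enol units are tied together covalently before oxidation: 12 is converted with LiN(iPr)2 and Me2SiCl2 into the cyclic dimethylsilylene bis(enol ether) of 12 F1. One-electron oxidation of this neutral tethered bis-enol ether with (NH4)2Ce(NO3)6 and NaHCO3 in MeCN at −10 °C (tetravalent cerium, radical-cation pathway) should couple the two enol carbons within the eight-membered siloxane ring. Hydrolytic work-up and DBU equilibration would return 14.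

2. Step 8. Transfer of the bulky alkenyl group to the fully substituted β-carbon next to the quaternary centre may be slow or fail, with enolization or reduction of the enone taking over. The fallback sets out from 14 and comes back at 19. The smaller vinyl group is transferred first (CH2=CHMgBr, CuI, Me3SiCl, THF, −78 °C) to give the vinyl silyl enol ether F2. This is converted as in the main route into the vinyl enol triflate F3 (CsF, PhNTf2) and ethylated (Et2Zn, Pd(dppf)Cl2) to the vinyl tert-butyl ester F4. A Heck reaction of F4 with iodobenzene (Pd(OAc)2, Ag2CO3, DMF, 80 °C) would then build the (E)-styryl group and return 19.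

3. Step 6. Facial selectivity at C3a may be insufficient (attack from the ester face), and reactivity at the neopentylic β-carbon may be low. The fallback sets out from 8 and 9 and comes back at 12. The Michael addition is run reversibly as a Stork enamine reaction: heptan-4-one 9 is condensed with pyrrolidine to 1-(hept-3-en-4-yl)pyrrolidine F5, which adds to 8 in MeCN at 40 °C in the presence of AcOH. Under these conditions the adduct can revert by retro-Michael reaction, so the C3a epimer with the bulky side chain trans to the tert-butyl ester should accumulate under thermodynamic control; hydrolysis would give 12.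

Further compounds
F1 | step 7 | cyclic dimethylsilylene bis(enol ether) of 12 (silicon bridges the ring enol oxygen and the side-chain enol oxygen) | CC[C@]1(C(=O)OC(C)(C)C)C(CC)=CC(O2)=C[C@@H]1C(CC)C(=CCC)O[Si]2(C)C
F2 | step 8 | tert-butyl (1S,3S,3aR,4R,5S,7aR)-5-ethenyl-1,3,4,5-tetraethyl-2-oxo-7-(trimethylsilyloxy)-2,3,3a,4,5,7a-hexahydro-1H-indene-4-carboxylate | C[Si](C)(C)OC1=C[C@@](C=C)(CC)[C@](CC)(C(=O)OC(C)(C)C)[C@@H]2[C@@H]1[C@H](CC)C(=O)[C@H]2CC
F3 | step 8 | tert-butyl (1S,3S,3aR,4R,5S,7aR)-5-ethenyl-1,3,4,5-tetraethyl-2-oxo-7-[(trifluoromethanesulfonyl)oxy]-2,3,3a,4,5,7a-hexahydro-1H-indene-4-carboxylate | O=S(=O)(OC1=C[C@@](C=C)(CC)[C@](CC)(C(=O)OC(C)(C)C)[C@@H]2[C@@H]1[C@H](CC)C(=O)[C@H]2CC)C(F)(F)F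
F4 | step 8 | tert-butyl (1S,3S,3aR,4R,5S,7aR)-5-ethenyl-1,3,4,5,7-pentaethyl-2-oxo-2,3,3a,4,5,7a-hexahydro-1H-indene-4-carboxylate | CCC1=C[C@@](C=C)(CC)[C@](CC)(C(=O)OC(C)(C)C)[C@@H]2[C@@H]1[C@H](CC)C(=O)[C@H]2CC
F5 | step 6 | 1-(hept-3-en-4-yl)pyrrolidine | CCC=C(CCC)N1CCCC1
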